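Start from 3.17, the constant of the step that makes target over that of the step that eats it, a selectivity factor of sorts.

    spent carrier + capture agent → trapped intermediate (k1 = 4.8 L mol⁻¹ s⁻¹)
    spent carrier + salt in the second phase ⇌ fresh carrier + spent salt in the second phase (K2 = 2.4, k2 = 2.6 L mol⁻¹ s⁻¹)
    starting material + target → side product (k3 = 1.8 L mol⁻¹ s⁻¹)
    starting material + fresh carrier → target + spent carrier (k4 = 5.7 L mol⁻¹ s⁻¹)

in all of them: starting material 0.20 M; salt in the second phase 0.500 M; capture agent 0.0200 M; time 40 s; volume of the second phase over the first 1.0
- theta: spent carrier 4.0 mM
- epsilon: spent carrier 8.0 mM
- beta: spent carrier 15 mM
- zeta: spent carrier 30 mM
- alpha: spent carrier 60 mM

- in percentages every species weighs as the starting material in it: one side product counts as two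
- in the second phase: salt in the second phase, spent salt in the second phase; everything else is in the first
- charges count per volume of the first phase; a concentration in a rate is the amount of a species over the volume of its own phase; every rate counts per litre of the first phase
- "hardly changes" means that all values lie within two and a half points (for a concentration: within two and a half percent of the largest)
- run time (theta): 40 s

- amount of target at the end, in percent of the starting material charged for theta, epsilon, beta, zeta, alpha, in this order
- the course of these numbers from the first flask to the last (falls, then rises / falls all the way / rises, then falls / rises all the way / hardly changes)

Watch target, not starting material. Step 4 makes it and step 3 uses it, each with one starting material, so the two rates match when [target] equals 3.17 times [fresh carrier], whatever starting material is left. In theta, with starting material as charged, target has a half-life of 1.9 s against step 3, short beside the 40 s run, so it can follow that balance.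

Now put the whole catalyst charge in as fresh carrier and divide by the charge of starting material. That gives the ceiling, the balance level of target as a share of the starting material charged: 6.33 % for theta and 95.0 % for alpha. My reckoning then multiplies the ceiling by the fraction of catalyst left as fresh carrier.

That fraction stays below one, so each flask should end under its ceiling. It should also grow with the charge. In theta the capture agent outweighs the catalyst and can trap all of it, but in alpha the same 0.0200 M matches a third of the catalyst. So I commit to a row that rises all the way, and by more than the factor of 15.0 between the two ceilings. I give no point values; the forecast does.

The forecast gave 1 %, 3.8 %, 10 %, 24 % and 39 %, a course that rises all the way, on the grounds that “it scales with the amount of live carrier”.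

The flasks give 1.08 %, 3.29 %, 9.54 %, 22.5 % and 38.2 %, a course that rises all the way, and the ends lie a factor of 35.4 apart. One number was not enough, but in theta, with 59.9 % of the starting material still there, the ceiling times the final share of the catalyst charge standing as fresh carrier, 14.9 %, gives 0.943 %. In epsilon, with 30.4 % of the starting material still there, a ceiling of 12.7 % and a share of 22.8 %, it gives 2.90 %. In alpha the same product, 55.0 %, stands above the reading, with starting material at 0 % by the end. The target missing in alpha went through step 3: take that step out of alpha and target goes from 38.2 % to 99.9 %.

The numbers of this flask belong to no real substance; the run is a simulation.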